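## Structural features

The target is a germacranolide: a ten-membered carbocycle (C1–C10) trans-fused across C6–C7 to an α-methylene-γ-butyrolactone (oxygen on C6, C12 carbonyl, C11, exocyclic C13). All locants below follow this numbering, with C14 the carboxyl carbon on C10 and C15 the methyl on C4. The ring holds one trisubstituted alkene, C1=C10, in which C2 and C9 are cis and the C14 acid is trans to C2, and two cis-oxiranes on neighbouring bond pairs (C2–C3 and C4–C5), so that C10=C1–C2(O)C3–C4(O)C5 is a vinylogous vicinal bis-epoxide. Eight stereocentres stand in a row from C2 to C9: the two oxiranes are joined C3 to C4, the C4–C5 oxirane oxygen and the lactone oxygen on C6 are threo, C6/C7 are trans, and C8 and C9 carry two different esters (an epoxyangelate with two more centres, and an acetate). Fragile groups are the allylic C2–C3 oxirane and the tertiary C4 oxirane carbon (acid, Lewis acid, low-valent metals), the α-methylene lactone (nucleophiles), the vicinal esters (acyl shift) and, in open-chain precursors, the γ-hydrogen of a butenolide and any ester conjugated to the vinyl epoxide. The real difficulty is to close a ten-membered ring that already contains three cis-locked two-carbon units while C7 and C8 are set, and to keep O8, O9 and O14 apart until the end. The key step uses the fact that C7 is the β-carbon of the C12 lactone and C8 bears oxygen: C7–C8 joins the β-carbon of a butenolide (C7=C11) to a carbonyl carbon (C8 aldehyde), the polarity pattern of a ketyl radical conjugate addition.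

## Logic of the disconnections

**44 to 41.** Cut: the C14–O bonds gained on oxidation and the O9–acetyl bond. A free acid and an acetate with α-hydrogens would not pass the enolate and single-electron steps, and late oxidation means no γ,δ-epoxy enoate exists before ring closure. This leaves 41, a diol with one primary allylic and one secondary hydroxyl. The forward steps (42, 43) must oxidise only the primary hydroxyl, acetylate O9 without moving the O8 ester, and end with a chlorite oxidation that spares epoxides and the exocyclic alkene.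

**41 to 40.** Cut: O9–Si and O14–Si. A triethylsilyl ether on O9 and a tert-butyldimethylsilyl ether on O14 both fall to buffered fluoride in one operation. The forward step must not open an oxirane or shift the O8 acyl group.

**40 to 37.** Cut: C11=C13. The Michael acceptor is introduced only after the acylation. This leaves the saturated lactone 37. The forward step must enolise the lactone beside a hindered ester that has no α-hydrogen.

**37 to 31 and 35.** Cut: O8–acyl. O8 is the only free hydroxyl after ring closure, so no protecting group is spent, and acylation at once stops the lactone from moving from O6 to O8. 35 is traced through 34 and 33 to 32 by cutting its two oxirane C–O bonds. The forward step must acylate a hindered secondary alcohol under conditions mild to epoxides.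

**31 to 30.** Cut: C7–C8, the one ring bond whose ends are a carbonyl carbon and an enoate β-carbon. This removes the ring and two stereocentres and leaves an open chain that carries every other centre. The configurations of 30 and 31 were checked centre by centre against 44 and agree at C2–C6 and C9, so only protecting groups were changed. The forward step must reduce the aldehyde in preference to the butenolide and the allylic oxirane, close a ten-membered ring faster than the ketyl dimerises, and control C7 and C8.

**30 to 28.** Cut: the C8 oxidation level (through 29). The aldehyde is released last, by a basic oxidative cleavage of a primary silyl ether. An acetal is avoided because its hydrolysis would need acid beside two epoxides.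

**28 to 21 and 25.** Cut: C9–C10, with the C9 configuration corrected through 26 and 27. An alkenyl metal at C10 brings in C8 and C9 without touching the alkene geometry; 25 comes from 22 through 23. The forward steps need an alkenyl addition that tolerates lactone and epoxides, and a reagent-controlled ketone reduction.

**21 to 15 and 18.** Cut: C1=C10. A carbonyl-stabilised ylide places C2 trans to the carbonyl carbon, which is the relation of C2 to C14, and the bromine on the ylide carbon marks the place of C9. C14 arrives as an aldehyde because borohydride (19 to 20) spares the butenolide, whereas an ester would need a hydride reagent that does not. 18 comes from 16. The forward step must olefinate an epimerisable cis-epoxy aldehyde without base.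

**15 to 13.** Cut: C2–O and C3–O (through 14). The primary allylic hydroxyl of 13 lets a titanium tartrate catalyst choose the alkene and its face. The forward step is an epoxidation of a cis-allylic alcohol with a quaternary neighbour.

**13 to 10.** Cut: the O6–C12 lactone bond and the four C–H bonds added to two alkynes (through 12 and 11). The butenolide appears only after C6 has served as a free hydroxyl, so a 5-formylbutenolide, which would lose its configuration through its hydroxyfuran tautomer, is never needed, and no hydride step meets the lactone. The forward step must stop at the alkenes.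

**10 to 9.** Cut: C4–O and C5–O. The free C6 hydroxyl and the cis substituent on C4 of 9 allow substrate control (threo).

**9 to 6 and 7.** Cut: C6–C7. A catalyst-controlled alkynylation sets C6, from which C4 and C5 follow.

**6 to 3 and 4, and 3 to 1.** Cut: C3–C4 (through 5) and C4–I. The Z geometry of C4=C5 comes from a hydroxyl-directed trans-hydroalumination and is carried unchanged.

## Other disconnections considered

**Alternative 1:** The cut is C7–C11 together with C8–O, on a ten-membered ring that already exists. In the forward step the bromoacetal A1 gives a primary radical that closes 5-exo onto C7, and the C8 radical is trapped by TEMPO to give A2.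
- In its favour: the 5-exo closure of haloacetals is among the most dependable radical reactions, and it installs C11/C12 and the C8 oxygen in one operation. No single-electron reductant meets the allylic oxirane, so C14 can stay an ester; on this point it is better than the chosen plan, which spends four steps on C14.
- Against it: the ten-membered ring of A1 must first be made by another macrocyclization, so the main problem is moved and not solved. A 5-exo closure onto a ring alkene normally gives a cis-fused bicycle, whereas C6/C7 must be trans, so the outcome would rest on the conformation of the cyclodecadiene. Nothing but transannular shielding directs TEMPO at C8. A2 then needs N–O cleavage and oxidation of the lactol ether to the lactone beside two epoxides.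
- Comparison: equal on the later α-methylenation; better on chemoselectivity and on C14; worse on ring construction, on prediction of C7 and C8, and by about three steps after the key step.

**Alternative 2:** The cut is one C–O bond in each oxirane. In the forward step base converts A3 (C2 hydroxyl, 3,4-epoxide, C5 mesylate) to A4: the C2 alkoxide opens the 3,4-epoxide at C3, and the C4 alkoxide then displaces the mesylate.
- In its favour: both oxiranes appear after ring and lactone are in place and never meet a reductant or a Lewis acid, a real advantage over the chosen plan. Both closures are stereospecific inversions, and the irreversible mesylate displacement pulls the epoxide-migration equilibrium forward.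
- Against it: A3 needs four adjacent centres, two of them (C3, C5) opposite to the target, on a macrocycle that must be made some other way. Both displacements need anti-periplanar alignment inside a ten-membered ring. Elimination of the mesylate and reversal of the first step compete, and the base meets a lactone.
- Comparison: it forms no ring and sets no new centre, against one ring and two centres in the chosen step. It is better as protection of the oxiranes and could be combined with a C7–C8 closure if the oxiranes did not survive SmI2. It is worse in step economy, because the C2–C5 tetrad costs more than two epoxidations.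

**Alternative 3:** The cut is C5–C6. In the forward step CrCl2 with catalytic NiCl2 turns the Z-alkenyl iodide of A5 into an alkenylchromium that adds to the C6 aldehyde and gives A6.
- In its favour: this ring closure has solid precedent for medium rings, which the chosen step has not; on certainty of the ring-forming reaction it is better. It tolerates the C14 ester, so no redox detour is needed. The new C6 hydroxyl can direct the C4=C5 epoxidation and then lactonise.
- Against it: C6 is set in the ring closure without a strong control element. The C6 aldehyde of A5 has an acidic C7 hydrogen next to a β-alkoxy group. The alkenyl metal sits beside the allylic 2,3-oxirane. After A6, epoxidation at C4–C5 and lactonisation are still to come. A5 must carry the C7/C8/C9 triad, to be built by acyclic stereocontrol.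
- Comparison: equal in ring size and in bonds formed; better in precedent and in the handling of C14; worse in that it sets one centre instead of two in the ring closure and needs three acyclic centres made beforehand.

Key step: step 21

Assumptions and conventions:
- The zinc complex of (S,S)-ProPhenol is taken to add the alkynyl group to the face of 6 that gives 9; if its facial sense is the reverse, the (R,R)-ligand is used and nothing else changes.
- In names, "unit B" stands for the residue (2R,3R)-3-[(2R,3R)-2-methyl-3-((S)-5-oxo-2,5-dihydrofuran-2-yl)oxiran-2-yl]oxiran-2-yl, that is C2–C7 with C11, C12 and C15.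

## Route

Step 1
Reactants: 1 but-2-yn-1-ol
Product: 3 (Z)-3-iodobut-2-en-1-ol, via cyclic alkenylalanate 2 (not isolated)
Conditions: NaAlH2(OCH2CH2OMe)2, THF, 0 °C to rt; then I2, THF, −78 to 0 °C
Reagents that add atoms: iodine, II
Why: Hydroxyl-directed trans-hydroalumination of a propargylic alcohol delivers hydride to C5 and leaves aluminium on C4 in a five-membered alkoxyalanate, cis to the carbinol; iodinolysis with retention fixes the Z geometry that becomes the cis C3/C6 relation of the 4,5-oxirane.

Step 2
Reactants: 3 (Z)-3-iodobut-2-en-1-ol; 4 tert-butyldimethyl(prop-2-yn-1-yloxy)silane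
Product: 5 (Z)-6-(tert-butyldimethylsilyloxy)-3-methylhex-2-en-4-yn-1-ol
Conditions: Pd(PPh3)2Cl2 (2 mol%), CuI (4 mol%), Et3N, THF, rt
Reagents that add atoms: none
Why: Sonogashira coupling forms C3–C4 with retention of the alkenyl iodide geometry and tolerates the free allylic hydroxyl.

Step 3
Reactants: 5 (Z)-6-(tert-butyldimethylsilyloxy)-3-methylhex-2-en-4-yn-1-ol
Product: 6 (Z)-6-(tert-butyldimethylsilyloxy)-3-methylhex-2-en-4-ynal
Conditions: MnO2, CH2Cl2, rt
Reagents that add atoms: none
Why: Allylic oxidation with MnO2 is neutral and should keep the Z-enal; at the enyne stage the aldehyde cannot close to a 2H-pyran as a cis-dienal would.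

Step 4
Reactants: 6 (Z)-6-(tert-butyldimethylsilyloxy)-3-methylhex-2-en-4-ynal; 7 methyl propiolate
Product: 9 methyl (4R,5Z)-9-(tert-butyldimethylsilyloxy)-4-hydroxy-6-methylnon-5-ene-2,7-diynoate, via methylzinc alkynylide 8 (not isolated)
Conditions: (S,S)-ProPhenol (20 mol%), Me2Zn, Ph3PO (40 mol%), toluene, 0 °C
Reagents that add atoms: none
Why: Zinc–ProPhenol catalysed asymmetric alkynylation of an enal forms C6–C7; the dinuclear zinc catalyst selects the aldehyde face and sets C6 (R here by priority change, the same spatial arrangement as 6S of the target).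

Step 5
Reactants: 9 methyl (4R,5Z)-9-(tert-butyldimethylsilyloxy)-4-hydroxy-6-methylnon-5-ene-2,7-diynoate
Product: 10 methyl (4S)-4-hydroxy-4-[(2R,3S)-3-methyl-3-(3-(tert-butyldimethylsilyloxy)prop-1-ynyl)oxiran-2-yl]but-2-ynoate
Conditions: mCPBA, NaHCO3, CH2Cl2, 0 °C to rt
Reagents that add atoms: 3-chloroperoxybenzoic acid, O=C(OO)c1cccc(Cl)c1
Why: Hydroxyl-directed peracid epoxidation of a Z-allylic alcohol: 1,3-allylic strain keeps H6 in the alkene plane, so oxygen is delivered to the face of the hydroxyl and gives the cis-4,5-oxirane threo to O6; alkynes and the ynoate are inert to the peracid.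

Step 6
Reactants: 10 methyl (4S)-4-hydroxy-4-[(2R,3S)-3-methyl-3-(3-(tert-butyldimethylsilyloxy)prop-1-ynyl)oxiran-2-yl]but-2-ynoate
Product: 12 (5S)-5-[(2R,3S)-3-methyl-3-((Z)-3-(tert-butyldimethylsilyloxy)prop-1-enyl)oxiran-2-yl]furan-2(5H)-one, via hydroxy cis-enoate 11 (not isolated)
Conditions: H2 (1 atm), Pd/CaCO3/Pb(OAc)2, quinoline, EtOAc, rt; then SiO2, CH2Cl2, rt
Reagents that add atoms: none
Why: Lindlar cis-semihydrogenation of both alkynes gives the Z C2=C3 alkene and a Z γ-hydroxy enoate that lactonises to the butenolide; alkynyl oxiranes are known to pass these conditions as cis-vinyl oxiranes.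

Step 7
Reactants: 12 (5S)-5-[(2R,3S)-3-methyl-3-((Z)-3-(tert-butyldimethylsilyloxy)prop-1-enyl)oxiran-2-yl]furan-2(5H)-one
Product: 13 (5S)-5-[(2R,3S)-3-((Z)-3-hydroxyprop-1-enyl)-3-methyloxiran-2-yl]furan-2(5H)-one
Conditions: Bu4NF, AcOH (1:1), THF, 0 °C
Reagents that add atoms: none
Why: Buffered fluoride cleaves the primary allylic silyl ether; the buffer protects the butenolide from base and the tertiary allylic oxirane from acid.

Step 8
Reactants: 13 (5S)-5-[(2R,3S)-3-((Z)-3-hydroxyprop-1-enyl)-3-methyloxiran-2-yl]furan-2(5H)-one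
Product: 14 (5S)-5-[(2R,3R)-3-[(2R,3R)-3-(hydroxymethyl)oxiran-2-yl]-3-methyloxiran-2-yl]furan-2(5H)-one
Conditions: Ti(OiPr)4 (0.3 equiv), D-(−)-diisopropyl tartrate (0.36 equiv), t-BuOOH, 4 Å MS, CH2Cl2, −20 °C
Reagents that add atoms: tert-butyl hydroperoxide, CC(C)(C)OO
Why: Sharpless asymmetric epoxidation of the cis-allylic alcohol; the D-(−)-tartrate complex delivers oxygen to the face that gives 2R,3R, syn addition to the Z alkene gives the cis-oxirane, and only the alkene allylic to the hydroxyl reacts.

Step 9
Reactants: 14 (5S)-5-[(2R,3R)-3-[(2R,3R)-3-(hydroxymethyl)oxiran-2-yl]-3-methyloxiran-2-yl]furan-2(5H)-one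
Product: 15 (2S,3R)-3-[(2R,3R)-2-methyl-3-((S)-5-oxo-2,5-dihydrofuran-2-yl)oxiran-2-yl]oxirane-2-carbaldehyde
Conditions: Dess–Martin periodinane, NaHCO3, CH2Cl2, 0 °C
Reagents that add atoms: none
Why: Dess–Martin oxidation under buffered, non-basic conditions should keep the cis-epoxy aldehyde from epimerising; it is used at once.

Step 10
Reactants: 16 (triphenylphosphoranylidene)acetaldehyde
Product: 18 2-bromo-2-(triphenylphosphoranylidene)acetaldehyde, via bromophosphonium bromide 17 (not isolated)
Conditions: Br2, CH2Cl2, 0 °C; then aq. NaOH, 0 °C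
Reagents that add atoms: bromine, BrBr
Why: C-bromination of a stabilised ylide followed by deprotonation of the phosphonium salt is the usual route to α-halo stabilised ylides.

Step 11
Reactants: 15 (2S,3R)-3-[(2R,3R)-2-methyl-3-((S)-5-oxo-2,5-dihydrofuran-2-yl)oxiran-2-yl]oxirane-2-carbaldehyde; 18 2-bromo-2-(triphenylphosphoranylidene)acetaldehyde
Product: 19 (Z)-2-bromo-3-(unit B)prop-2-enal
Conditions: toluene, 50 °C
Reagents that add atoms: none
Why: Wittig olefination with a formyl-stabilised ylide needs no base; it places C2 trans to the formyl carbon (future C14) and hence cis to bromine, which marks the place of C9.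

Step 12
Reactants: 19 (Z)-2-bromo-3-(unit B)prop-2-enal
Product: 20 (Z)-2-bromo-3-(unit B)prop-2-en-1-ol
Conditions: NaBH4, CeCl3·7H2O, MeOH/THF, −40 °C
Reagents that add atoms: none
Why: Luche 1,2-reduction takes the aldehyde much faster than the butenolide, which is why C14 was brought in as an aldehyde and not as an ester.

Step 13
Reactants: 20 (Z)-2-bromo-3-(unit B)prop-2-en-1-ol
Product: 21 tert-butyl[(Z)-2-bromo-3-(unit B)prop-2-enyloxy]dimethylsilane
Conditions: t-BuMe2SiCl, imidazole, DMF, 0 °C
Reagents that add atoms: tert-butyldimethylsilyl chloride, CC(C)(C)[Si](C)(C)Cl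
Why: Standard silylation of a primary allylic alcohol; C14 is carried as a silyl ether so that no γ,δ-epoxy enoate meets SmI2.

Step 14
Reactants: 22 (Z)-but-2-ene-1,4-diol
Product: 23 (Z)-1,4-bis(triethylsilyloxy)but-2-ene
Conditions: Et3SiCl, imidazole, CH2Cl2, 0 °C
Reagents that add atoms: chlorotriethylsilane, CC[Si](CC)(CC)Cl
Why: Standard bis-silylation of a diol.

Step 15
Reactants: 23 (Z)-1,4-bis(triethylsilyloxy)but-2-ene
Product: 25 2-(triethylsilyloxy)acetaldehyde, via ozonide 24 (not isolated)
Conditions: O3, CH2Cl2, −78 °C; then PPh3, −78 °C to rt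
Reagents that add atoms: ozone, [O-][O+]=O
Why: Ozonolysis of a symmetrical alkene with reductive work-up gives two equivalents of the α-silyloxy aldehyde.

Step 16
Reactants: 21 tert-butyl[(Z)-2-bromo-3-(unit B)prop-2-enyloxy]dimethylsilane; 25 2-(triethylsilyloxy)acetaldehyde
Product: 26 (3Z)-3-[(tert-butyldimethylsilyloxy)methyl]-1-(triethylsilyloxy)-4-(unit B)but-3-en-2-ol (both C9 epimers)
Conditions: CrCl2 (6 equiv), NiCl2 (5 mol%), DMSO/THF, rt
Reagents that add atoms: none
Why: Nozaki–Hiyama–Kishi coupling: zerovalent nickel inserts into C10–Br, transmetalation gives an alkenylchromium that adds only to the aldehyde with retention of alkene geometry; lactone, oxiranes and silyl ethers are tolerated, and the C9 mixture converges in steps 17 and 18.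

Step 17
Reactants: 26 (3Z)-3-[(tert-butyldimethylsilyloxy)methyl]-1-(triethylsilyloxy)-4-(unit B)but-3-en-2-ol (both C9 epimers)
Product: 27 (3Z)-3-[(tert-butyldimethylsilyloxy)methyl]-1-(triethylsilyloxy)-4-(unit B)but-3-en-2-one
Conditions: Dess–Martin periodinane, NaHCO3, CH2Cl2, 0 °C
Reagents that add atoms: none
Why: Dess–Martin oxidation of the allylic alcohol mixture to one enone; the C9 carbonyl is cis to an sp3 carbon, so no oxa-electrocyclisation is possible.

Step 18
Reactants: 27 (3Z)-3-[(tert-butyldimethylsilyloxy)methyl]-1-(triethylsilyloxy)-4-(unit B)but-3-en-2-one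
Product: 28 (2S,3Z)-3-[(tert-butyldimethylsilyloxy)methyl]-1-(triethylsilyloxy)-4-(unit B)but-3-en-2-ol
Conditions: (S)-2-methyl-CBS-oxazaborolidine (0.5 equiv), BH3·SMe2, THF, −40 °C
Reagents that add atoms: none
Why: Corey–Bakshi–Shibata reduction: the substituted alkenyl group is the large and CH2OSiEt3 the small substituent, so the (S)-catalyst delivers hydride to the face that gives 9S; lactone and oxiranes should be inert at this temperature.

Step 19
Reactants: 28 (2S,3Z)-3-[(tert-butyldimethylsilyloxy)methyl]-1-(triethylsilyloxy)-4-(unit B)but-3-en-2-ol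
Product: 29 (2S,3Z)-3-[(tert-butyldimethylsilyloxy)methyl]-1,2-bis(triethylsilyloxy)-4-(unit B)but-3-ene
Conditions: Et3SiOTf, 2,6-lutidine, CH2Cl2, −78 °C
Reagents that add atoms: triethylsilyl trifluoromethanesulfonate, CC[Si](CC)(CC)OS(=O)(=O)C(F)(F)F
Why: Silylation of a secondary allylic alcohol; triethylsilyl on O9 is chosen so that it leaves with the O14 silyl group in one late fluoride step.

Step 20
Reactants: 29 (2S,3Z)-3-[(tert-butyldimethylsilyloxy)methyl]-1,2-bis(triethylsilyloxy)-4-(unit B)but-3-ene
Product: 30 (2S,3Z)-3-[(tert-butyldimethylsilyloxy)methyl]-2-(triethylsilyloxy)-4-(unit B)but-3-enal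
Conditions: (COCl)2, DMSO, CH2Cl2, −78 °C; then Et3N, −78 to −20 °C
Reagents that add atoms: none
Why: Swern conditions cleave and oxidise a primary triethylsilyl ether directly while secondary triethylsilyl and tert-butyldimethylsilyl ethers survive; the aldehyde is thus released under base, with no acid beside the two oxiranes.

Step 21
Reactants: 30 (2S,3Z)-3-[(tert-butyldimethylsilyloxy)methyl]-2-(triethylsilyloxy)-4-(unit B)but-3-enal
Product: 31 (1(10)Z,2R,3R,4R,5R,6S,7R,8S,9S)-14-(tert-butyldimethylsilyloxy)-2,3:4,5-diepoxy-8-hydroxy-9-(triethylsilyloxy)germacr-1(10)-en-12,6-olide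
Conditions: SmI2 (2.5 equiv), THF, −78 °C, 30 added over 6 h (final 2 mM); then t-BuOH, pH 7 phosphate buffer, −78 °C
Reagents that add atoms: none
Why: Proposed new method: SmI2 ketyl–olefin cyclisation onto unsaturated esters and lactones is the closest known reaction type and is established for five- to eight-membered rings, not for ten; the reasoning is that the α-silyloxy aldehyde is reduced first to the C8 ketyl, which adds as a nucleophilic radical to C7, the β-carbon of the butenolide, and the C11 radical so formed is reduced by a second SmI2 to a trivalent samarium enolate that is protonated on quench. The ring closes 10-exo-trig with respect to C7=C11; three of the ring bonds (C1=C10, C2–C3, C4–C5) are locked cis, so only five single bonds have to be frozen and the chain is bent so that C8 lies near C7. C7 is controlled by C6: the chain leaves C6 on one face of the butenolide and the ketyl adds to the other, which gives the trans C6/C7 fusion as in radical additions to γ-substituted butenolides. C8 is controlled by a trivalent samarium bridge between the ketyl oxygen and the lactone carbonyl, which holds O8 syn-clinal to C11, and by the C9 silyloxy group, whose C–O bond should lie anti to the ketyl C–O bond; both lead to 8S. The step needs chemoselectivity for the aldehyde over the butenolide and the allylic oxirane, which is served by leaving out HMPA, by −78 °C and by C14 being a silyl ether and not an ester. It also needs ring closure to beat pinacol dimerisation and simple reduction, which is served by slow addition into excess SmI2 at high dilution and by adding the proton source only at the end; the cold neutral quench protonates enolate and alkoxide together and should keep the lactone on O6.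

Step 22
Reactants: 32 angelic acid
Product: 33 (Z)-2-methylbut-2-en-1-ol
Conditions: LiAlH4, Et2O, 0 °C
Reagents that add atoms: none
Why: Hydride reduction of the acid to the primary allylic alcohol with retention of the Z geometry.

Step 23
Reactants: 33 (Z)-2-methylbut-2-en-1-ol
Product: 34 [(2S,3R)-2,3-dimethyloxiran-2-yl]methanol
Conditions: Ti(OiPr)4 (10 mol%), L-(+)-diethyl tartrate (12 mol%), t-BuOOH, 4 Å MS, CH2Cl2, −20 °C
Reagents that add atoms: tert-butyl hydroperoxide, CC(C)(C)OO
Why: Sharpless asymmetric epoxidation of a trisubstituted allylic alcohol; the L-(+)-tartrate complex gives the 2S,3R epoxy alcohol, and syn addition keeps C1 and the C3 methyl cis.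

Step 24
Reactants: 34 [(2S,3R)-2,3-dimethyloxiran-2-yl]methanol
Product: 35 (2R,3R)-2,3-dimethyloxirane-2-carboxylic acid
Conditions: RuCl3·xH2O (2 mol%), NaIO4, MeCN/EtOAc/H2O, rt
Reagents that add atoms: water, O
Why: Catalytic ruthenium tetroxide oxidation of a primary alcohol to the acid leaves the oxirane untouched; the descriptor at C2 changes by priority only.

Step 25
Reactants: 31 (1(10)Z,2R,3R,4R,5R,6S,7R,8S,9S)-14-(tert-butyldimethylsilyloxy)-2,3:4,5-diepoxy-8-hydroxy-9-(triethylsilyloxy)germacr-1(10)-en-12,6-olide; 35 (2R,3R)-2,3-dimethyloxirane-2-carboxylic acid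
Product: 37 8-O-[(2R,3R)-2,3-dimethyloxirane-2-carbonyl] derivative of 31, via mixed anhydride 36 (not isolated)
Conditions: 2,4,6-trichlorobenzoyl chloride, Et3N, THF, rt; then 31, DMAP, toluene, rt
Reagents that add atoms: none
Why: Yamaguchi esterification acylates the hindered C8 hydroxyl, the only free hydroxyl; doing it directly after ring closure blocks migration of the lactone from O6 to O8.

Step 26
Reactants: 37 8-O-[(2R,3R)-2,3-dimethyloxirane-2-carbonyl] derivative of 31
Product: 40 (1(10)Z)-14-(tert-butyldimethylsilyloxy)-2,3:4,5-diepoxy-8-[(2R,3R)-2,3-dimethyloxirane-2-carbonyloxy]-9-(triethylsilyloxy)germacra-1(10),11(13)-dien-12,6-olide, via Mannich base 38 (not isolated), via ammonium iodide 39 (not isolated)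
Conditions: LiN(iPr)2, THF, −78 °C; CH2=NMe2+ I−, −78 °C to rt; then MeI, MeOH, rt; then NaHCO3, CH2Cl2/H2O, rt
Reagents that add atoms: N,N-dimethylmethyleneiminium iodide, C=[N+](C)C.[I-]
Why: Mannich reaction of the lactone lithium enolate with Eschenmoser's salt, N-methylation and E1cB loss of trimethylamine give C11=C13; the C8 ester has no α-hydrogen and a hindered carbonyl, and the silyl ethers tolerate the base.

Step 27
Reactants: 40 (1(10)Z)-14-(tert-butyldimethylsilyloxy)-2,3:4,5-diepoxy-8-[(2R,3R)-2,3-dimethyloxirane-2-carbonyloxy]-9-(triethylsilyloxy)germacra-1(10),11(13)-dien-12,6-olide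
Product: 41 (1(10)Z)-2,3:4,5-diepoxy-8-[(2R,3R)-2,3-dimethyloxirane-2-carbonyloxy]-9,14-dihydroxygermacra-1(10),11(13)-dien-12,6-olide
Conditions: HF·pyridine, pyridine, THF, 0 °C to rt
Reagents that add atoms: none
Why: Buffered fluoride removes the secondary triethylsilyl and the primary allylic tert-butyldimethylsilyl ether in one operation; the mildly acidic medium should not promote O8 to O9 acyl shift.

Step 28
Reactants: 41 (1(10)Z)-2,3:4,5-diepoxy-8-[(2R,3R)-2,3-dimethyloxirane-2-carbonyloxy]-9,14-dihydroxygermacra-1(10),11(13)-dien-12,6-olide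
Product: 42 (1(10)E)-2,3:4,5-diepoxy-8-[(2R,3R)-2,3-dimethyloxirane-2-carbonyloxy]-9-hydroxy-14-oxogermacra-1(10),11(13)-dien-12,6-olide
Conditions: TEMPO (10 mol%), PhI(OAc)2, CH2Cl2, rt
Reagents that add atoms: none
Why: Oxoammonium oxidation is selective for the primary over the secondary allylic alcohol and stops at the enal; the alkene geometry is unchanged (the descriptor changes by priority).

Step 29
Reactants: 42 (1(10)E)-2,3:4,5-diepoxy-8-[(2R,3R)-2,3-dimethyloxirane-2-carbonyloxy]-9-hydroxy-14-oxogermacra-1(10),11(13)-dien-12,6-olide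
Product: 43 (1(10)E)-9-acetoxy-2,3:4,5-diepoxy-8-[(2R,3R)-2,3-dimethyloxirane-2-carbonyloxy]-14-oxogermacra-1(10),11(13)-dien-12,6-olide
Conditions: Ac2O, pyridine, DMAP (cat.), CH2Cl2, 0 °C
Reagents that add atoms: acetic anhydride, CC(=O)OC(C)=O
Why: Standard acetylation of the single remaining hydroxyl.

Step 30
Reactants: 43 (1(10)E)-9-acetoxy-2,3:4,5-diepoxy-8-[(2R,3R)-2,3-dimethyloxirane-2-carbonyloxy]-14-oxogermacra-1(10),11(13)-dien-12,6-olide
Product: 44 target
Conditions: NaClO2, NaH2PO4, 2-methyl-2-butene, t-BuOH/H2O, 0 °C to rt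
Reagents that add atoms: sodium chlorite, [Na+].[O-]Cl=O
Why: Pinnick oxidation of the enal to the acid; the scavenger removes hypochlorite, so the oxiranes and the electron-poor alkenes should be untouched.

## Compound list

1 | but-2-yn-1-ol | CC#CCO | starting material
2 | cyclic (Z)-alkenyl alkoxyalanate, sodium salt | CC1=CCO[Al-]1(OCCOC)OCCOC.[Na+] | intermediate
3 | (Z)-3-iodobut-2-en-1-ol | C/C(I)=C/CO | intermediate
4 | tert-butyldimethyl(prop-2-yn-1-yloxy)silane | C#CCO[Si](C)(C)C(C)(C)C | starting material
5 | (Z)-6-(tert-butyldimethylsilyloxy)-3-methylhex-2-en-4-yn-1-ol | C/C(C#CCO[Si](C)(C)C(C)(C)C)=C/CO | intermediate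
6 | (Z)-6-(tert-butyldimethylsilyloxy)-3-methylhex-2-en-4-ynal | C/C(C#CCO[Si](C)(C)C(C)(C)C)=C/C=O | intermediate
7 | methyl propiolate | C#CC(=O)OC | starting material
8 | methyl 3-(methylzincio)propiolate | COC(=O)C#C[Zn]C | intermediate
9 | methyl (4R,5Z)-9-(tert-butyldimethylsilyloxy)-4-hydroxy-6-methylnon-5-ene-2,7-diynoate | C/C(C#CCO[Si](C)(C)C(C)(C)C)=C/[C@@H](O)C#CC(=O)OC | intermediate
10 | methyl (4S)-4-hydroxy-4-[(2R,3S)-3-methyl-3-(3-(tert-butyldimethylsilyloxy)prop-1-ynyl)oxiran-2-yl]but-2-ynoate | CC(C)(C)[Si](C)(C)OCC#C[C@]1(C)O[C@@H]1[C@@H](O)C#CC(=O)OC | intermediate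
11 | methyl (2Z,4S)-4-hydroxy-4-[(2R,3S)-3-methyl-3-((Z)-3-(tert-butyldimethylsilyloxy)prop-1-enyl)oxiran-2-yl]but-2-enoate | CC(C)(C)[Si](C)(C)OC/C=C\[C@]1(C)O[C@@H]1[C@@H](O)/C=C\C(=O)OC | intermediate
12 | (5S)-5-[(2R,3S)-3-methyl-3-((Z)-3-(tert-butyldimethylsilyloxy)prop-1-enyl)oxiran-2-yl]furan-2(5H)-one | CC(C)(C)[Si](C)(C)OC/C=C\[C@]1(C)O[C@@H]1[C@H]1OC(=O)C=C1 | intermediate
13 | (5S)-5-[(2R,3S)-3-((Z)-3-hydroxyprop-1-enyl)-3-methyloxiran-2-yl]furan-2(5H)-one | OC/C=C\[C@]1(C)O[C@@H]1[C@H]1OC(=O)C=C1 | intermediate
14 | (5S)-5-[(2R,3R)-3-[(2R,3R)-3-(hydroxymethyl)oxiran-2-yl]-3-methyloxiran-2-yl]furan-2(5H)-one | OC[C@H]1O[C@H]1[C@]1(C)O[C@@H]1[C@H]1OC(=O)C=C1 | intermediate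
15 | (2S,3R)-3-[(2R,3R)-2-methyl-3-((S)-5-oxo-2,5-dihydrofuran-2-yl)oxiran-2-yl]oxirane-2-carbaldehyde | O=C[C@H]1O[C@H]1[C@]1(C)O[C@@H]1[C@H]1OC(=O)C=C1 | intermediate
16 | (triphenylphosphoranylidene)acetaldehyde | O=CC=P(c1ccccc1)(c1ccccc1)c1ccccc1 | starting material
17 | (1-bromo-2-oxoethyl)triphenylphosphonium bromide | O=CC(Br)[P+](c1ccccc1)(c1ccccc1)c1ccccc1.[Br-] | intermediate
18 | 2-bromo-2-(triphenylphosphoranylidene)acetaldehyde | O=CC(Br)=P(c1ccccc1)(c1ccccc1)c1ccccc1 | intermediate
19 | (Z)-2-bromo-3-(unit B)prop-2-enal | O=C/C(Br)=C/[C@H]1O[C@H]1[C@]1(C)O[C@@H]1[C@H]1OC(=O)C=C1 | intermediate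
20 | (Z)-2-bromo-3-(unit B)prop-2-en-1-ol | OC/C(Br)=C/[C@H]1O[C@H]1[C@]1(C)O[C@@H]1[C@H]1OC(=O)C=C1 | intermediate
21 | tert-butyl[(Z)-2-bromo-3-(unit B)prop-2-enyloxy]dimethylsilane | CC(C)(C)[Si](C)(C)OC/C(Br)=C/[C@H]1O[C@H]1[C@]1(C)O[C@@H]1[C@H]1OC(=O)C=C1 | intermediate
22 | (Z)-but-2-ene-1,4-diol | OC/C=C\CO | starting material
23 | (Z)-1,4-bis(triethylsilyloxy)but-2-ene | CC[Si](CC)(CC)OC/C=C\CO[Si](CC)(CC)CC | intermediate
24 | 3,5-bis[(triethylsilyloxy)methyl]-1,2,4-trioxolane | CC[Si](CC)(CC)OCC1OOC(CO[Si](CC)(CC)CC)O1 | intermediate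
25 | 2-(triethylsilyloxy)acetaldehyde | CC[Si](CC)(CC)OCC=O | intermediate
26 | (3Z)-3-[(tert-butyldimethylsilyloxy)methyl]-1-(triethylsilyloxy)-4-(unit B)but-3-en-2-ol, both C9 epimers | CC[Si](CC)(CC)OCC(O)/C(CO[Si](C)(C)C(C)(C)C)=C\[C@H]1O[C@H]1[C@]1(C)O[C@@H]1[C@H]1OC(=O)C=C1 | intermediate
27 | (3Z)-3-[(tert-butyldimethylsilyloxy)methyl]-1-(triethylsilyloxy)-4-(unit B)but-3-en-2-one | CC[Si](CC)(CC)OCC(=O)/C(CO[Si](C)(C)C(C)(C)C)=C\[C@H]1O[C@H]1[C@]1(C)O[C@@H]1[C@H]1OC(=O)C=C1 | intermediate
28 | (2S,3Z)-3-[(tert-butyldimethylsilyloxy)methyl]-1-(triethylsilyloxy)-4-(unit B)but-3-en-2-ol | CC[Si](CC)(CC)OC[C@@H](O)/C(CO[Si](C)(C)C(C)(C)C)=C\[C@H]1O[C@H]1[C@]1(C)O[C@@H]1[C@H]1OC(=O)C=C1 | intermediate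
29 | (2S,3Z)-3-[(tert-butyldimethylsilyloxy)methyl]-1,2-bis(triethylsilyloxy)-4-(unit B)but-3-ene | CC[Si](CC)(CC)OC[C@@H](O[Si](CC)(CC)CC)/C(CO[Si](C)(C)C(C)(C)C)=C\[C@H]1O[C@H]1[C@]1(C)O[C@@H]1[C@H]1OC(=O)C=C1 | intermediate
30 | (2S,3Z)-3-[(tert-butyldimethylsilyloxy)methyl]-2-(triethylsilyloxy)-4-(unit B)but-3-enal (ring-closure precursor) | O=C[C@@H](O[Si](CC)(CC)CC)/C(CO[Si](C)(C)C(C)(C)C)=C\[C@H]1O[C@H]1[C@]1(C)O[C@@H]1[C@H]1OC(=O)C=C1 | intermediate
31 | (1(10)Z,2R,3R,4R,5R,6S,7R,8S,9S)-14-(tert-butyldimethylsilyloxy)-2,3:4,5-diepoxy-8-hydroxy-9-(triethylsilyloxy)germacr-1(10)-en-12,6-olide | C1C(=O)O[C@H]2[C@H]1[C@H](O)[C@@H](O[Si](CC)(CC)CC)/C(CO[Si](C)(C)C(C)(C)C)=C\[C@H]1O[C@H]1[C@]1(C)O[C@H]21 | intermediate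
32 | angelic acid, (Z)-2-methylbut-2-enoic acid | C/C=C(/C)C(=O)O | starting material
33 | (Z)-2-methylbut-2-en-1-ol | C/C=C(/C)CO | intermediate
34 | [(2S,3R)-2,3-dimethyloxiran-2-yl]methanol | OC[C@]1(C)O[C@@H]1C | intermediate
35 | (2R,3R)-2,3-dimethyloxirane-2-carboxylic acid | OC(=O)[C@]1(C)O[C@@H]1C | intermediate
36 | (2R,3R)-2,3-dimethyloxirane-2-carboxylic 2,4,6-trichlorobenzoic anhydride | O=C(OC(=O)[C@]1(C)O[C@@H]1C)c1c(Cl)cc(Cl)cc1Cl | intermediate
37 | 8-O-[(2R,3R)-2,3-dimethyloxirane-2-carbonyl] derivative of 31 | C1C(=O)O[C@H]2[C@H]1[C@H](OC(=O)[C@]1(C)O[C@@H]1C)[C@@H](O[Si](CC)(CC)CC)/C(CO[Si](C)(C)C(C)(C)C)=C\[C@H]1O[C@H]1[C@]1(C)O[C@H]21 | intermediate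
38 | 11-(dimethylaminomethyl) derivative of 37, C11 epimers | CN(C)CC1C(=O)O[C@H]2[C@H]1[C@H](OC(=O)[C@]1(C)O[C@@H]1C)[C@@H](O[Si](CC)(CC)CC)/C(CO[Si](C)(C)C(C)(C)C)=C\[C@H]1O[C@H]1[C@]1(C)O[C@H]21 | intermediate
39 | 11-(trimethylammoniomethyl) derivative of 37, iodide | C[N+](C)(C)CC1C(=O)O[C@H]2[C@H]1[C@H](OC(=O)[C@]1(C)O[C@@H]1C)[C@@H](O[Si](CC)(CC)CC)/C(CO[Si](C)(C)C(C)(C)C)=C\[C@H]1O[C@H]1[C@]1(C)O[C@H]21.[I-] | intermediate
40 | (1(10)Z)-14-(tert-butyldimethylsilyloxy)-2,3:4,5-diepoxy-8-[(2R,3R)-2,3-dimethyloxirane-2-carbonyloxy]-9-(triethylsilyloxy)germacra-1(10),11(13)-dien-12,6-olide | C=C1C(=O)O[C@H]2[C@H]1[C@H](OC(=O)[C@]1(C)O[C@@H]1C)[C@@H](O[Si](CC)(CC)CC)/C(CO[Si](C)(C)C(C)(C)C)=C\[C@H]1O[C@H]1[C@]1(C)O[C@H]21 | intermediate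
41 | (1(10)Z)-2,3:4,5-diepoxy-8-[(2R,3R)-2,3-dimethyloxirane-2-carbonyloxy]-9,14-dihydroxygermacra-1(10),11(13)-dien-12,6-olide | C=C1C(=O)O[C@H]2[C@H]1[C@H](OC(=O)[C@]1(C)O[C@@H]1C)[C@@H](O)/C(CO)=C\[C@H]1O[C@H]1[C@]1(C)O[C@H]21 | intermediate
42 | (1(10)E)-2,3:4,5-diepoxy-8-[(2R,3R)-2,3-dimethyloxirane-2-carbonyloxy]-9-hydroxy-14-oxogermacra-1(10),11(13)-dien-12,6-olide | C=C1C(=O)O[C@H]2[C@H]1[C@H](OC(=O)[C@]1(C)O[C@@H]1C)[C@@H](O)/C(C=O)=C\[C@H]1O[C@H]1[C@]1(C)O[C@H]21 | intermediate
43 | (1(10)E)-9-acetoxy-2,3:4,5-diepoxy-8-[(2R,3R)-2,3-dimethyloxirane-2-carbonyloxy]-14-oxogermacra-1(10),11(13)-dien-12,6-olide | C=C1C(=O)O[C@H]2[C@H]1[C@H](OC(=O)[C@]1(C)O[C@@H]1C)[C@@H](OC(C)=O)/C(C=O)=C\[C@H]1O[C@H]1[C@]1(C)O[C@H]21 | intermediate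
44 | target | C=C1C(=O)O[C@H]2[C@H]1[C@H](OC(=O)[C@]1(C)O[C@@H]1C)[C@@H](OC(C)=O)/C(C(=O)O)=C\[C@H]1O[C@H]1[C@]1(C)O[C@H]21 | target

## Step count and least certain steps

Total: 30 steps. Longest linear sequence: 24 steps (1–9, 11–13, 16–21, 25–30). Side branches: step 10; steps 14–15; steps 22–24.

**Step 21 (key step).** The ten-membered closure is slow, so the ketyl may dimerise or be reduced to the primary alcohol before it reaches C7. Electron transfer to the butenolide or reductive opening of the allylic oxirane may compete. After closure the C8 alkoxide may attack C12 and move the lactone to O8. Facial selection at C8 may also be poor, because the samarium bridge has to form inside a medium-ring transition state. The fallback uses known radical chemistry without a reductant. It sets out from 30: addition of PhSeSiMe3 to the aldehyde should give the O-trimethylsilyl hemiselenoacetal F1. Slow addition of Bu3SnH and AIBN in benzene at 80 °C and high dilution (tin hydride radical macrocyclisation of an α-oxygenated radical onto an enoate acceptor) should give the C8 trimethylsilyl ether F2. Aqueous AcOH/THF then removes the trimethylsilyl group, and the route is rejoined at 31.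

**Step 8.** Oxygen transfer to a cis-allylic alcohol with a quaternary oxirane neighbour may be slow, the catalyst may have to act against the intrinsic facial bias of the substrate, and the titanium alkoxide may open the tertiary allylic 4,5-oxirane. The fallback builds the 2,3-oxirane by C–C bond formation. It sets out from 13: ozonolysis of the C2=C3 alkene through the ozonide F3 should give the α-quaternary epoxy aldehyde F4. Addition of (Z)-γ-chloroallyl-B(Ipc)2 (from allyl chloride, lithium dicyclohexylamide, Ipc2BOMe and BF3·OEt2, reagent enantiomer chosen for the 3S carbinol) should give the syn-chlorohydrin F5. DBU closes it to the cis-vinyl oxirane F6, and a second ozonolysis through the ozonide F7 returns to the route at 15.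

**Step 5.** Facial selection may be poor because both the cis substituent on C4 and the second substituent on C6 are slim alkynyl groups, which weakens the 1,3-allylic strain that fixes the reactive conformer; the electron-poor enyne may also react slowly. The fallback uses reagent control for the oxirane and for C6. It sets out from 5: Sharpless epoxidation with D-(−)-diisopropyl tartrate should give the epoxy alcohol F8. Dess–Martin oxidation gives the epoxy aldehyde F9, and the lithium acetylide of 7 (LiN(SiMe3)2, THF, −78 °C) gives the C6-epimeric carbinols F10. Dess–Martin oxidation gives the ynone F11, and reduction with (R)-2-methyl-CBS-oxazaborolidine and catecholborane, the alkyne acting as the small group, returns to the route at 10.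

**Step 16.** Insertion into the hindered alkenyl bromide may be sluggish, and the low-valent nickel and divalent chromium may ionise or reduce the allylic 2,3-oxirane during the long reaction. The fallback makes the more reactive iodide by another sequence, which also avoids the doubly stabilised bromo ylide of step 11. It sets out from 15: Wittig reaction with 16 should give the epoxy enal F12. α-Iodination (I2, DMAP, K2CO3, THF/H2O) gives the iodo enal F13, Luche reduction gives the iodo alcohol F14, and silylation gives the silyl ether F15. The coupling with 25 can then run at lower temperature with less nickel, and the route is rejoined at 26.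

**Step 26.** The C11 enolate may attack the O8 ester carbonyl through a five-membered transition state (acyl transfer from oxygen to carbon), or enolisation may be incomplete beside the bulky C8 and C9 groups. The fallback changes the order so that no ester is present. It sets out from 31: N-(trimethylsilyl)imidazole should give the silyl ether F2. The same enolate sequence then leads through the Mannich base F16 and the ammonium iodide F17 to the α-methylene lactone F18. Aqueous AcOH/THF gives the hydroxy lactone F19, and Yamaguchi esterification with 35 through 36 returns to the route at 40.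

## Further compounds

F1 | step 21 | O-trimethylsilyl hemiselenoacetal of 30, C8 epimers | C[Si](C)(C)OC([Se]c1ccccc1)[C@@H](O[Si](CC)(CC)CC)/C(CO[Si](C)(C)C(C)(C)C)=C\[C@H]1O[C@H]1[C@]1(C)O[C@@H]1[C@H]1OC(=O)C=C1
F2 | step 21 | 8-O-trimethylsilyl ether of 31 | C1C(=O)O[C@H]2[C@H]1[C@H](O[Si](C)(C)C)[C@@H](O[Si](CC)(CC)CC)/C(CO[Si](C)(C)C(C)(C)C)=C\[C@H]1O[C@H]1[C@]1(C)O[C@H]21
F3 | step 8 | ozonide of 13 | OCC1OOC(O1)[C@]1(C)O[C@@H]1[C@H]1OC(=O)C=C1
F4 | step 8 | (2R,3R)-2-methyl-3-((S)-5-oxo-2,5-dihydrofuran-2-yl)oxirane-2-carbaldehyde | O=C[C@]1(C)O[C@@H]1[C@H]1OC(=O)C=C1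
F5 | step 8 | syn-chlorohydrin, 2-chloro-1-(epoxy butenolide)but-3-en-1-ol | C=C[C@H](Cl)[C@@H](O)[C@]1(C)O[C@@H]1[C@H]1OC(=O)C=C1
F6 | step 8 | cis-vinyl bis-oxirane | C=C[C@H]1O[C@H]1[C@]1(C)O[C@@H]1[C@H]1OC(=O)C=C1
F7 | step 8 | ozonide of F6 | C1OOC(O1)[C@H]1O[C@H]1[C@]1(C)O[C@@H]1[C@H]1OC(=O)C=C1
F8 | step 5 | [(2R,3S)-3-methyl-3-(3-(tert-butyldimethylsilyloxy)prop-1-ynyl)oxiran-2-yl]methanol | CC(C)(C)[Si](C)(C)OCC#C[C@]1(C)O[C@@H]1CO
F9 | step 5 | corresponding oxirane-2-carbaldehyde | CC(C)(C)[Si](C)(C)OCC#C[C@]1(C)O[C@@H]1C=O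
F10 | step 5 | C6-epimeric mixture corresponding to 10 | CC(C)(C)[Si](C)(C)OCC#C[C@]1(C)O[C@@H]1C(O)C#CC(=O)OC
F11 | step 5 | ynone, methyl 4-oxo-4-(epoxide)but-2-ynoate | CC(C)(C)[Si](C)(C)OCC#C[C@]1(C)O[C@@H]1C(=O)C#CC(=O)OC
F12 | step 16 | (E)-3-(unit B)prop-2-enal | O=C/C=C/[C@H]1O[C@H]1[C@]1(C)O[C@@H]1[C@H]1OC(=O)C=C1
F13 | step 16 | (Z)-2-iodo-3-(unit B)prop-2-enal | O=C/C(I)=C/[C@H]1O[C@H]1[C@]1(C)O[C@@H]1[C@H]1OC(=O)C=C1
F14 | step 16 | (Z)-2-iodo-3-(unit B)prop-2-en-1-ol | OC/C(I)=C/[C@H]1O[C@H]1[C@]1(C)O[C@@H]1[C@H]1OC(=O)C=C1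
F15 | step 16 | tert-butyl[(Z)-2-iodo-3-(unit B)prop-2-enyloxy]dimethylsilane | CC(C)(C)[Si](C)(C)OC/C(I)=C/[C@H]1O[C@H]1[C@]1(C)O[C@@H]1[C@H]1OC(=O)C=C1
F16 | step 26 | 11-(dimethylaminomethyl) derivative of F2, C11 epimers | CN(C)CC1C(=O)O[C@H]2[C@H]1[C@H](O[Si](C)(C)C)[C@@H](O[Si](CC)(CC)CC)/C(CO[Si](C)(C)C(C)(C)C)=C\[C@H]1O[C@H]1[C@]1(C)O[C@H]21
F17 | step 26 | 11-(trimethylammoniomethyl) derivative of F2, iodide | C[N+](C)(C)CC1C(=O)O[C@H]2[C@H]1[C@H](O[Si](C)(C)C)[C@@H](O[Si](CC)(CC)CC)/C(CO[Si](C)(C)C(C)(C)C)=C\[C@H]1O[C@H]1[C@]1(C)O[C@H]21.[I-]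
F18 | step 26 | 11(13)-methylene derivative of F2 | C=C1C(=O)O[C@H]2[C@H]1[C@H](O[Si](C)(C)C)[C@@H](O[Si](CC)(CC)CC)/C(CO[Si](C)(C)C(C)(C)C)=C\[C@H]1O[C@H]1[C@]1(C)O[C@H]21
F19 | step 26 | 11(13)-methylene derivative of 31 | C=C1C(=O)O[C@H]2[C@H]1[C@H](O)[C@@H](O[Si](CC)(CC)CC)/C(CO[Si](C)(C)C(C)(C)C)=C\[C@H]1O[C@H]1[C@]1(C)O[C@H]21
A1 | alternative 1 | ten-membered 7,8-alkene with 2-bromo-1-ethoxyethyl ether on O6 | BrCC(OCC)O[C@H]1/C=C/[C@@H](O[Si](C)(C)C(C)(C)C)/C(C(=O)OCC[Si](C)(C)C)=C\[C@H]2O[C@H]2[C@]2(C)O[C@H]12
A2 | alternative 1 | bicyclic lactol ethyl ether with C8 alkoxyamine | C1C(OCC)O[C@H]2[C@H]1[C@H](ON1C(C)(C)CCCC1(C)C)[C@@H](O[Si](C)(C)C(C)(C)C)/C(C(=O)OCC[Si](C)(C)C)=C\[C@H]1O[C@H]1[C@]1(C)O[C@H]21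
A3 | alternative 2 | ten-membered lactone with C2 hydroxyl, 3,4-epoxide and C5 mesylate | C1C(=O)O[C@H]2[C@H]1[C@H](OCc1ccc(OC)cc1)[C@@H](O[Si](C)(C)C(C)(C)C)/C(C(=O)OCC[Si](C)(C)C)=C\[C@@H](O)[C@@H]1O[C@]1(C)[C@H]2OS(C)(=O)=O
A4 | alternative 2 | ten-membered 2,3:4,5-bis-epoxide | C1C(=O)O[C@H]2[C@H]1[C@H](OCc1ccc(OC)cc1)[C@@H](O[Si](C)(C)C(C)(C)C)/C(C(=O)OCC[Si](C)(C)C)=C\[C@H]1O[C@H]1[C@]1(C)O[C@H]21
A5 | alternative 3 | open-chain C6 aldehyde with (Z)-alkenyl iodide at C5 | O=C[C@H](CC(=O)OC)[C@H](OCc1ccc(OC)cc1)[C@@H](O[Si](C)(C)C(C)(C)C)/C(C(=O)OCC[Si](C)(C)C)=C\[C@H]1O[C@H]1/C(C)=C\I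
A6 | alternative 3 | ten-membered allylic alcohol with 2,3-epoxide | [C@@H]1(CC(=O)OC)[C@H](OCc2ccc(OC)cc2)[C@@H](O[Si](C)(C)C(C)(C)C)/C(C(=O)OCC[Si](C)(C)C)=C\[C@H]2O[C@H]2/C(C)=C\[C@H]1O
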